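**Retrosynthetic overview**
1. The last step joins the two halves at C6–CH2. A primary alkylzinc made from decalin iodide 32 attacks the cyclic peroxycarbenium ion made from peroxyketal 11, and axial attack sets C6. No hydroperoxide oxa-Michael closure and no late alkene peroxidation is used.
2. The dioxane ring is made first (fragment 1). A hydroperoxyketal from ozonolysis in MeOH opens a trans-β-lactone at C4 by 6-exo-tet SN2, which inverts C3, keeps C2 and frees the acid.
3. β-Lactone 6 comes from a catalytic asymmetric ketene–aldehyde [2+2], then a trans-selective enolate methylation.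
4. In the decalin (fragment 2), ring A comes from an auxiliary-controlled endo Diels–Alder reaction that sets both fusion centres. Ring B is then closed by ring-closing metathesis to the cis-fused enone 27.
5. Me2CuLi and then MeI deliver both methyl groups from the convex face (decalin C3 and C2). Tebbe methylenation and conversion of OH to iodide follow.

Assumption: the decalin is numbered C1 (methylidene or C=O carbon), C2 (quaternary), C3 (CHMe), C4, C4a, C5–C8, C8a; the aluminium catalyst of step 1 is made beforehand from L-valinol and is not counted.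

**Fragment 1 (steps 1–4)**

Step 1
Reactants: 1 4-methylpent-4-enal; 2 acetyl bromide
Product: 4 (4S)-4-(3-methylbut-3-en-1-yl)oxetan-2-one, via ketene 3 (not isolated)
Conditions: iPr2NEt, MeAl[N(Tf)CH(iPr)CH2]2NBn (10 mol %, from L-valinol), CH2Cl2, −50 °C
Reagents that add atoms: none
Why: Catalytic asymmetric ketene–aldehyde [2+2] cyclocondensation in which ketene 3, made in situ, adds to one face of the catalyst-bound aldehyde, so lactone C4 (the later dioxane C3, still to be inverted) is set as S, the sense this catalyst gives with unbranched aliphatic aldehydes.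

Step 2
Reactants: 4 (4S)-4-(3-methylbut-3-en-1-yl)oxetan-2-one
Product: 6 (3S,4S)-3-methyl-4-(3-methylbut-3-en-1-yl)oxetan-2-one (trans), via sodium enolate 5 (not isolated)
Conditions: NaN(SiMe3)2, THF, −100 → −78 °C; MeI (5 equiv)
Reagents that add atoms: iodomethane, CI
Why: β-Lactone enolate alkylation in which the flat four-ring enolate 5 is methylated on the face away from the C4 side chain, so the new methyl centre (later C2 of the propanoate) comes out trans (3S), while the very low temperature holds back self-acylation.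

Step 3
Reactants: 6 (3S,4S)-3-methyl-4-(3-methylbut-3-en-1-yl)oxetan-2-one
Product: 8 (3S,4S)-4-(3-hydroperoxy-3-methoxybutyl)-3-methyloxetan-2-one (ketal carbon 1:1), via carbonyl oxide 7 (not isolated)
Conditions: O3, CH2Cl2–MeOH 4:1, −78 °C; N2 purge, no reductant
Reagents that add atoms: ozone, [O-][O+]=O; methanol, CO
Why: Criegee ozonolysis in a participating solvent, in which the 1,1-disubstituted alkene splits into formaldehyde and the more substituted carbonyl oxide 7, methanol traps 7 as the α-methoxy hydroperoxide, the neutral cold medium leaves the lactone untouched, and the unselective ketal centre is erased in step 16.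

Step 4
Reactants: 8 (3S,4S)-4-(3-hydroperoxy-3-methoxybutyl)-3-methyloxetan-2-one
Product: 11 methyl (2S)-2-[(3R)-6-methoxy-6-methyl-1,2-dioxan-3-yl]propanoate (C6 epimer mixture), via caesium peroxide 9 (not isolated), via caesium carboxylate 10 (not isolated)
Conditions: Cs2CO3 (1.0 equiv), DMF (0.01 M), 0 °C → rt; then MeI
Reagents that add atoms: iodomethane, CI
Why: Proposed new method: the peroxide anion 9 is placed for a 6-exo-tet SN2 attack on lactone C4 with alkyl–oxygen cleavage (strain release, carboxylate as leaving group), which is favoured over attack at the carbonyl (eight-membered perester) and over E1cB loss (the lactone α-C–H is orthogonal to the C–O bond), so C4 is inverted to the 3R dioxane centre, C2 is kept and carboxylate 10 is then O-methylated, the closest known reaction types being SN2 opening of 4-alkyl-β-lactones by azide or sulfonamide anions and intramolecular alkylation of hydroperoxyketals by secondary sulfonates.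

**Fragment 2 (steps 5–15)**

Step 5
Reactants: 12 3-bromobut-3-en-1-ol
Product: 13 [(3-bromobut-3-en-1-yl)oxy](tert-butyl)dimethylsilane
Conditions: TBSCl, imidazole, CH2Cl2, rt
Reagents that add atoms: tert-butyldimethylsilyl chloride, CC(C)(C)[Si](C)(C)Cl
Why: Standard imidazole-promoted silyl ether protection that masks the alcohol for the organolithium, cuprate and titanium steps, with no stereocentre formed.

Step 6
Reactants: 14 (4R)-4-benzyl-1,3-oxazolidin-2-one; 15 acryloyl chloride
Product: 17 (4R)-3-acryloyl-4-benzyl-1,3-oxazolidin-2-one, via lithium oxazolidinonide 16 (not isolated)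
Conditions: n-BuLi, THF, −78 °C; then 15
Reagents that add atoms: none
Why: N-Acylation of the lithiated Evans oxazolidinone 16 by the acid chloride, which leaves the auxiliary stereocentre untouched.

Step 7
Reactants: 18 2-methylbut-1-en-3-yne; 19 allyl bromide
Product: 21 (3E)-2-methylhepta-1,3,6-triene, via dienylzirconocene chloride 20 (not isolated)
Conditions: Cp2Zr(H)Cl, THF, rt; then 19, CuCl (10 mol %), 0 °C → rt
Reagents that add atoms: none
Why: Hydrozirconation adds syn to the terminal alkyne faster than to the 1,1-disubstituted alkene and places zirconium at the terminus, which fixes the E geometry, and the copper-catalysed allylation of alkenylzirconocene 20 retains it.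

Step 8
Reactants: 17 (4R)-3-acryloyl-4-benzyl-1,3-oxazolidin-2-one; 21 (3E)-2-methylhepta-1,3,6-triene
Product: 22 (4R)-4-benzyl-3-{[(1S,2R)-2-allyl-4-methylcyclohex-3-en-1-yl]carbonyl}-1,3-oxazolidin-2-one
Conditions: Et2AlCl (1.4 equiv), CH2Cl2, −78 °C
Reagents that add atoms: none
Why: Evans auxiliary-controlled Diels–Alder reaction in which the aluminium-chelated s-cis acryloyl imide is attacked on the face away from the benzyl group, the 1-alkyl and 3-methyl groups of the diene both direct the same ortho/para regiochemistry, and the endo transition state places carbonyl and allyl cis, which sets C1 (S) and C2 (R), the later fusion centres C8a and C4a.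

Step 9
Reactants: 22 Diels–Alder imide
Product: 23 (1S,2R)-2-allyl-N-methoxy-N,4-dimethylcyclohex-3-ene-1-carboxamide
Conditions: AlMe3, MeONHMe·HCl, CH2Cl2, −10 °C → rt
Reagents that add atoms: N,O-dimethylhydroxylamine hydrochloride, CNOC.Cl
Why: Weinreb transamidation in which the aluminium amide attacks the exocyclic imide carbonyl and releases the auxiliary under non-basic conditions, so the epimerisable α-centre keeps its cis relation.

Step 10
Reactants: 13 [(3-bromobut-3-en-1-yl)oxy](tert-butyl)dimethylsilane; 23 Weinreb amide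
Product: 26 1-[(1S,2R)-2-allyl-4-methylcyclohex-3-en-1-yl]-2-[2-(tert-butyldimethylsilyloxy)ethyl]prop-2-en-1-one, via vinyllithium 24 (not isolated), via lithium hemiaminal 25 (not isolated)
Conditions: 13, t-BuLi (2 equiv), Et2O, −78 °C; then 23, −78 → −20 °C; aq NH4Cl
Reagents that add atoms: none
Why: Weinreb ketone synthesis in which bromine–lithium exchange gives vinyllithium 24 and its chelated adduct 25 cannot over-add and collapses only on work-up, so the α-centre is not epimerised.

Step 11
Reactants: 26 α-methylene ketone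
Product: 27 (4aR,8aS)-2-[2-(tert-butyldimethylsilyloxy)ethyl]-6-methyl-4a,7,8,8a-tetrahydronaphthalen-1(4H)-one (cis-fused)
Conditions: second-generation Grubbs catalyst RuCl2(=CHPh)(PCy3)(SIMes) (5 mol %), CH2Cl2, 40 °C
Reagents that add atoms: none
Why: Ring-closing metathesis between the allyl group and the 1,1-disubstituted enone alkene closes ring B as a 2-substituted cyclohexenone, driven by loss of ethylene and helped by the cis arrangement of both arms, while the trisubstituted ring A alkene is inert and the neutral medium keeps the cis fusion.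

Step 12
Reactants: 27 cis-fused enone
Product: 29 (2R,3S,4aR,8aS)-2-[2-(tert-butyldimethylsilyloxy)ethyl]-2,3,6-trimethyl-3,4,4a,7,8,8a-hexahydronaphthalen-1(2H)-one, via lithium enolate 28 (not isolated)
Conditions: Me2CuLi (from CuI, MeLi), Et2O, −78 → −20 °C; then MeI, HMPA, THF, −20 → 0 °C
Reagents that add atoms: lithium dimethylcuprate, [Li+].C[Cu-]C; iodomethane, CI
Why: Gilman conjugate addition followed by enolate alkylation, in which ring A covers the concave face of the folded cis-fused enone, so the cuprate adds axially to C3 from the convex face, trans to the C4a–C5 bond (sets 3S), and the regiodefined enolate 28 is methylated axially from the same convex face because the other face is blocked by the pseudoaxial C8 methylene, which puts the new methyl cis to the C3 methyl and to both fusion hydrogens and leaves the side chain equatorial (sets 2R).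

Step 13
Reactants: 29 α-quaternary ketone
Product: 30 tert-butyldimethyl{2-[(2R,3S,4aR,8aS)-2,3,6-trimethyl-1-methylidene-1,2,3,4,4a,7,8,8a-octahydronaphthalen-2-yl]ethoxy}silane
Conditions: Cp2Ti(μ-Cl)(μ-CH2)AlMe2, pyridine (cat.), toluene–THF, −40 °C → rt
Reagents that add atoms: Tebbe reagent, C[Al](C)Cl.C=[Ti](C1C=CC=C1)C1C=CC=C1
Why: Tebbe methylenation, whose small non-basic titanium methylidene Cp2Ti=CH2 reacts even with ketones flanked by a quaternary carbon and does not enolise them, so the C8a centre and the cis fusion are kept.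

Step 14
Reactants: 30 silyl ether
Product: 31 2-[(2R,3S,4aR,8aS)-2,3,6-trimethyl-1-methylidene-1,2,3,4,4a,7,8,8a-octahydronaphthalen-2-yl]ethanol
Conditions: HF·pyridine, pyridine, THF, 0 °C → rt
Reagents that add atoms: none
Why: Fluoride-driven desilylation under buffered conditions that do not isomerise the exocyclic alkene.

Step 15
Reactants: 31 primary alcohol
Product: 32 (2R,3S,4aR,8aS)-2-(2-iodoethyl)-2,3,6-trimethyl-1-methylidene-1,2,3,4,4a,7,8,8a-octahydronaphthalene
Conditions: I2, PPh3, imidazole, CH2Cl2, 0 °C
Reagents that add atoms: iodine, II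
Why: Appel-type iodination (SN2 on the alkoxyphosphonium salt) of an unhindered primary alcohol, with both alkenes and all stereocentres untouched.

**Union (step 16)**

Step 16
Reactants: 32 decalin iodide; 11 methyl (2S)-2-[(3R)-6-methoxy-6-methyl-1,2-dioxan-3-yl]propanoate
Product: 37 methyl (2S)-2-[(3R,6R)-6-methyl-6-{2-[(2R,3S,4aR,8aS)-2,3,6-trimethyl-1-methylidene-1,2,3,4,4a,7,8,8a-octahydronaphthalen-2-yl]ethyl}-1,2-dioxan-3-yl]propanoate, via alkyllithium 33 (not isolated), via alkylzinc bromide 34 (not isolated), via mixed dialkylzinc 35 (not isolated), via peroxycarbenium triflate 36 (not isolated)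
Conditions: 32, t-BuLi (2 equiv), Et2O–pentane, −78 °C; ZnBr2, −78 → 0 °C; Me3SiCH2Li, −78 °C; then 11, Me3SiOTf, CH2Cl2, −78 → −40 °C
Reagents that add atoms: none
Why: Proposed new method: Me3SiOTf removes the exocyclic methoxy group from either C6 epimer of 11 to give the same cyclic peroxycarbenium ion 36, a half-chair with the C3 side chain pseudoequatorial, and the mixed dialkylzinc 35 (Me3SiCH2 as non-transferable ligand) delivers its primary alkyl group along the axial trajectory that leads straight to the chair, so the new C–C bond ends cis to the C3 substituent (6R) with the methyl equatorial, the closest known reaction types being Lewis acid mediated allylsilane and enol silane additions to peroxycarbenium ions from 3-alkoxy-1,2-dioxanes and 3-alkoxy-1,2-dioxolanes, the 1,4-cis selective axial attack on 4-alkyl tetrahydropyranyl cations, and the alkylation of oxocarbenium and tertiary cations by dialkylzincs, which leaves endoperoxides and esters intact.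

**Compound list**
1 | 4-methylpent-4-enal | C=C(C)CCC=O | starting material
2 | acetyl bromide | CC(=O)Br | starting material
3 | ketene | C=C=O | intermediate
4 | (4S)-4-(3-methylbut-3-en-1-yl)oxetan-2-one | C=C(C)CC[C@H]1CC(=O)O1 | intermediate
5 | sodium enolate of 4 | C=C(C)CC[C@H]1C=C([O-])O1.[Na+] | intermediate
6 | (3S,4S)-3-methyl-4-(3-methylbut-3-en-1-yl)oxetan-2-one | C=C(C)CC[C@H]1[C@H](C)C(=O)O1 | intermediate
7 | carbonyl oxide from 6 | CC(=[O+][O-])CC[C@H]1[C@H](C)C(=O)O1 | intermediate
8 | (3S,4S)-4-(3-hydroperoxy-3-methoxybutyl)-3-methyloxetan-2-one | COC(C)(OO)CC[C@H]1[C@H](C)C(=O)O1 | intermediate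
9 | caesium peroxide salt of 8 | COC(C)(O[O-])CC[C@H]1[C@H](C)C(=O)O1.[Cs+] | intermediate
10 | caesium (2S)-2-[(3R)-6-methoxy-6-methyl-1,2-dioxan-3-yl]propanoate | COC1(C)CC[C@H]([C@H](C)C(=O)[O-])OO1.[Cs+] | intermediate
11 | methyl (2S)-2-[(3R)-6-methoxy-6-methyl-1,2-dioxan-3-yl]propanoate (C6 mixture) | COC1(C)CC[C@H]([C@H](C)C(=O)OC)OO1 | intermediate
12 | 3-bromobut-3-en-1-ol | C=C(Br)CCO | starting material
13 | [(3-bromobut-3-en-1-yl)oxy](tert-butyl)dimethylsilane | C=C(Br)CCO[Si](C)(C)C(C)(C)C | intermediate
14 | (4R)-4-benzyl-1,3-oxazolidin-2-one | O=C1N[C@H](Cc2ccccc2)CO1 | starting material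
15 | acryloyl chloride | C=CC(=O)Cl | starting material
16 | lithium salt of 14 | O=C1[N-][C@H](Cc2ccccc2)CO1.[Li+] | intermediate
17 | (4R)-3-acryloyl-4-benzyl-1,3-oxazolidin-2-one | C=CC(=O)N1[C@H](Cc2ccccc2)COC1=O | intermediate
18 | 2-methylbut-1-en-3-yne | C=C(C)C#C | starting material
19 | allyl bromide | C=CCBr | starting material
20 | chloro[(1E)-3-methylbuta-1,3-dien-1-yl]zirconocene | C=C(C)/C=C/[Zr](Cl)(C1C=CC=C1)C1C=CC=C1 | intermediate
21 | (3E)-2-methylhepta-1,3,6-triene | C=C(C)/C=C/CC=C | intermediate
22 | (4R)-4-benzyl-3-{[(1S,2R)-2-allyl-4-methylcyclohex-3-en-1-yl]carbonyl}-1,3-oxazolidin-2-one | O=C([C@H]1CCC(C)=C[C@H]1CC=C)N1[C@H](Cc2ccccc2)COC1=O | intermediate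
23 | (1S,2R)-2-allyl-N-methoxy-N,4-dimethylcyclohex-3-ene-1-carboxamide | CON(C)C(=O)[C@H]1CCC(C)=C[C@H]1CC=C | intermediate
24 | [4-(tert-butyldimethylsilyloxy)but-1-en-2-yl]lithium | [Li]C(=C)CCO[Si](C)(C)C(C)(C)C | intermediate
25 | lithium hemiaminal from 23 and 24 | [Li+].[O-]C(N(C)OC)(C(=C)CCO[Si](C)(C)C(C)(C)C)[C@H]1CCC(C)=C[C@H]1CC=C | intermediate
26 | 1-[(1S,2R)-2-allyl-4-methylcyclohex-3-en-1-yl]-2-[2-(tert-butyldimethylsilyloxy)ethyl]prop-2-en-1-one | C=C(CCO[Si](C)(C)C(C)(C)C)C(=O)[C@H]1CCC(C)=C[C@H]1CC=C | intermediate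
27 | (4aR,8aS)-2-[2-(tert-butyldimethylsilyloxy)ethyl]-6-methyl-4a,7,8,8a-tetrahydronaphthalen-1(4H)-one | O=C1[C@H]2CCC(C)=C[C@H]2CC=C1CCO[Si](C)(C)C(C)(C)C | intermediate
28 | lithium enolate after methyl addition to 27 | [Li+].[O-]C=1[C@H]2CCC(C)=C[C@H]2C[C@H](C)C=1CCO[Si](C)(C)C(C)(C)C | intermediate
29 | (2R,3S,4aR,8aS)-2-[2-(tert-butyldimethylsilyloxy)ethyl]-2,3,6-trimethyl-3,4,4a,7,8,8a-hexahydronaphthalen-1(2H)-one | O=C1[C@H]2CCC(C)=C[C@H]2C[C@H](C)[C@@]1(C)CCO[Si](C)(C)C(C)(C)C | intermediate
30 | 1-methylidene analogue of 29 (2R,3S,4aR,8aS) | C=C1[C@H]2CCC(C)=C[C@H]2C[C@H](C)[C@@]1(C)CCO[Si](C)(C)C(C)(C)C | intermediate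
31 | 2-[(2R,3S,4aR,8aS)-2,3,6-trimethyl-1-methylidene-1,2,3,4,4a,7,8,8a-octahydronaphthalen-2-yl]ethanol | C=C1[C@H]2CCC(C)=C[C@H]2C[C@H](C)[C@@]1(C)CCO | intermediate
32 | (2R,3S,4aR,8aS)-2-(2-iodoethyl)-2,3,6-trimethyl-1-methylidene-1,2,3,4,4a,7,8,8a-octahydronaphthalene | C=C1[C@H]2CCC(C)=C[C@H]2C[C@H](C)[C@@]1(C)CCI | intermediate
33 | alkyllithium from 32 | C=C1[C@H]2CCC(C)=C[C@H]2C[C@H](C)[C@@]1(C)CC[Li] | intermediate
34 | alkylzinc bromide from 33 | C=C1[C@H]2CCC(C)=C[C@H]2C[C@H](C)[C@@]1(C)CC[Zn]Br | intermediate
35 | alkyl(trimethylsilylmethyl)zinc | C=C1[C@H]2CCC(C)=C[C@H]2C[C@H](C)[C@@]1(C)CC[Zn]C[Si](C)(C)C | intermediate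
36 | cyclic peroxycarbenium triflate from 11 | CC=1CC[C@H]([C@H](C)C(=O)OC)O[O+]=1.[O-]S(=O)(=O)C(F)(F)F | intermediate
37 | target, CNP0144520.2 | C=C1[C@H]2CCC(C)=C[C@H]2C[C@H](C)[C@@]1(C)CC[C@]1(C)CC[C@H]([C@H](C)C(=O)OC)OO1 | target

**Step count.** The route has 16 steps in total. The longest linear sequence is 10 steps (6, 8, 9, 10, 11, 12, 13, 14, 15, 16).

**Three steps most likely to fail**

**Step 16.** The alkylzinc may transfer a β-hydride to cation 36 or attack the O–O bond instead of forming the C–C bond.
- The fallback changes the nucleophile from an sp3 carbon to an sp carbon. Transfer of such a carbon from aluminium to oxocarbenium ions next to peroxides is established.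
- It sets out from alcohol 31 (with 11 as partner) and comes back to the route at 37.
- Dess–Martin oxidation gives 2-[(2R,3S,4aR,8aS)-2,3,6-trimethyl-1-methylidene-1,2,3,4,4a,7,8,8a-octahydronaphthalen-2-yl]acetaldehyde F1.
- One-pot enol nonaflate formation and elimination (C4F9SO2F, phosphazene base, DMF) gives the 2-ethynyl analogue of 31 F2.
- The dimethylaluminium acetylide of the alkyne (n-BuLi, then Me2AlCl) is added to 11 with BF3·OEt2 at −78 °C. The same axial attack gives the alkyne-bridged analogue of 37 F3.
- Diimide (2-nitrobenzenesulfonyl hydrazide, Et3N) then saturates the triple bond without touching the peroxide.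
- The hindered methylidene group and the trisubstituted alkene react more slowly, so the reduction has to be stopped as soon as the intermediate alkene is consumed.

**Step 4.** The peroxide anion may acylate intermolecularly, or the SN2 opening may be too slow.
- The fallback replaces the strained lactone by an open-chain sulfonate. It sets out from lactone 6 and comes back at 11.
- Mild methanolysis (MeOH, cat. Et3N–DMAP, acyl–oxygen cleavage, both centres retained) gives methyl (2S,3S)-3-hydroxy-2,6-dimethylhept-6-enoate F4.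
- MsCl and Et3N at −20 °C give methyl (2S,3S)-2,6-dimethyl-3-(methylsulfonyloxy)hept-6-enoate F5.
- Ozonolysis in CH2Cl2–MeOH gives methyl (2S,3S)-6-hydroperoxy-6-methoxy-2-methyl-3-(methylsulfonyloxy)heptanoate F6.
- One equivalent of Cs2CO3 in cold dilute DMF closes the dioxane by invertive displacement of the mesylate.
- The known weakness of this path is competing elimination to the enoate.

**Step 2.** α-Unsubstituted β-lactone enolates tend to self-condense, so the yield may be poor.
- The fallback moves the methylation to an acyclic dianion. It sets out from lactone 4 and comes back at 6.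
- Ethanolysis (EtOH, cat. K2CO3) gives ethyl (3S)-3-hydroxy-6-methylhept-6-enoate F7.
- Fráter–Seebach alkylation (LDA 2.2 equiv, then MeI, −78 → −20 °C, anti-selective through the chelated dianion) gives ethyl (2S,3S)-3-hydroxy-2,6-dimethylhept-6-enoate F8.
- LiOH gives (2S,3S)-3-hydroxy-2,6-dimethylhept-6-enoic acid F9.
- Carboxyl activation with PhSO2Cl in pyridine at 0 °C lactonises the acid with retention at both centres.

**Further compounds**
F1 | step 16 | 2-[(2R,3S,4aR,8aS)-2,3,6-trimethyl-1-methylidene-1,2,3,4,4a,7,8,8a-octahydronaphthalen-2-yl]acetaldehyde | C=C1[C@H]2CCC(C)=C[C@H]2C[C@H](C)[C@@]1(C)CC=O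
F2 | step 16 | 2-ethynyl analogue of 31 | C=C1[C@H]2CCC(C)=C[C@H]2C[C@H](C)[C@@]1(C)C#C
F3 | step 16 | alkyne-bridged analogue of 37 | C=C1[C@H]2CCC(C)=C[C@H]2C[C@H](C)[C@@]1(C)C#C[C@]1(C)CC[C@H]([C@H](C)C(=O)OC)OO1
F4 | step 4 | methyl (2S,3S)-3-hydroxy-2,6-dimethylhept-6-enoate | C=C(C)CC[C@H](O)[C@H](C)C(=O)OC
F5 | step 4 | methyl (2S,3S)-2,6-dimethyl-3-(methylsulfonyloxy)hept-6-enoate | C=C(C)CC[C@H](OS(C)(=O)=O)[C@H](C)C(=O)OC
F6 | step 4 | methyl (2S,3S)-6-hydroperoxy-6-methoxy-2-methyl-3-(methylsulfonyloxy)heptanoate | COC(C)(OO)CC[C@H](OS(C)(=O)=O)[C@H](C)C(=O)OC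
F7 | step 2 | ethyl (3S)-3-hydroxy-6-methylhept-6-enoate | C=C(C)CC[C@H](O)CC(=O)OCC
F8 | step 2 | ethyl (2S,3S)-3-hydroxy-2,6-dimethylhept-6-enoate | C=C(C)CC[C@H](O)[C@H](C)C(=O)OCC
F9 | step 2 | (2S,3S)-3-hydroxy-2,6-dimethylhept-6-enoic acid | C=C(C)CC[C@H](O)[C@H](C)C(=O)O
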